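The rate constants stand for no real mixture, and the outcome is calculated.

Early in a cold flask the first thing to ask is how much J has begun to move towards Q, and these are the flasks.

    J → E (k1 = 0.013 s⁻¹, Ea1 = 79.0 kJ mol⁻¹)
    J + Z → JZ (k2 = 0.50 L mol⁻¹ s⁻¹, Ea2 = 36.0 kJ mol⁻¹)
    E ⇌ Q (K3 = 0.89, k3 = 0.0075 s⁻¹, Ea3 = 87.0 kJ mol⁻¹, ΔH3 = −51.0 kJ mol⁻¹)
    Q ⇌ G (K4 = 0.94, k4 = 0.0041 s⁻¹, Ea4 = 83.0 kJ mol⁻¹, ΔH4 = −90.0 kJ mol⁻¹)
    E ⇌ D (K5 = 10, k5 = 0.0042 s⁻¹, Ea5 = 75.0 kJ mol⁻¹, ΔH5 = 33.0 kJ mol⁻¹)
    (constants at 20 °C)

the same everywhere: J 0.050 M; Z 5.00 mM; time 8.0 min
- Wednesday's: temperature −10 °C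
- Tuesday's: temperature 20 °C
- Sunday's: temperature −40 °C
- Saturday's: at 20 °C until 2.5 min, from then on at −40 °C

- the flask that comes out highest in amount of Q, in percent of the J charged, or "all alike" when all lie within 1.5 percentage points (Wednesday's / Tuesday's / Sunday's / Saturday's / all alike)
- Q at the end, in percent of the J charged, Wednesday's
- Q at the end, in percent of the J charged, Tuesday's
- Q at the end, in percent of the J charged, Sunday's
- Q at the end, in percent of the J charged, Saturday's

- at 20 °C the constants are as listed, elsewhere as the activation energies and enthalpies make them

What feeds Q at early times? Q forms from E at k3[E], and E forms from J at k1[J]. While [J] stands near its charge, E is fed at a steady, pseudo-zero-order rate, so [J] is the concentration to watch.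

What do you carry from flask to flask? The first clock: the rate constant of step 1 at the flask's temperature times the time, which is the share of charged J passed to E while [J] stands near its charge. In Sunday's flask it is 0.149%. Q then grows with the square of time, as half of the first clock times the same product for step 3. That product is 0.0369% in Sunday's flask, so I reckon Q there at <0.001%.

And in Wednesday's flask? The first clock is 15.5% and the step 3 product 6.15%, which gives 0.477%. This counts [J] at its charge, so I read it as high.

But at the start of Sunday's flask, J goes to Z 18 times as fast as to E. Doesn't that break the clock? No, because the charge of Z is 10.0% of the charge of J, and binding can take from [J] at most that share.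

What does the cold stretch of Saturday's flask do? At −40 °C, over the remaining time the first clock runs to 0.102% and the step 3 product to 0.0254%, so I expect Saturday's flask to end with about the Q it held at 2.5 min.

And the warm flasks? At 20 °C, k1 times the time is 1.95 by the change and 6.24 by the end of Tuesday's flask. Both stand above one, so the clock no longer holds, and my reckoning stops here without a figure for either flask.

The forecast names Saturday's as highest, with Q at 0.39% for Wednesday's, 15.3% for Tuesday's, <0.001% for Sunday's and 19.1% for Saturday's, on the ground that “quenching at 2.5 min freezes it near its peak”.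

The simulation gives Saturday's, with 0.409%, 15.4%, 0% and 18.9% in the same order. In Saturday's flask, the steps ran at 20 °C until 2.5 min, leaving J 12.3%, E 36.0% and Q 18.9%, and at the end J stood at 12.2%, E at 36.1% and Q at 18.9%. In Tuesday's flask, Q read 20.4% at 4.00 min and 15.4% at the end, while D reached 47.0%. One change that was run takes Saturday's Q away from the forecast's figure: with Z at 28.2 mM, Q in Saturday's flask has moved by 5 points.

Sunday's flask ended with E at 0.147% beside a first clock of 0.149%. The neighbour is Sunday's flask with Z at 0.020 M, or 0.400 equiv. The clock holds no [Z], so it stays 0.149%, with [J] now allowed to fall further. Computed, the neighbour ends with E 0.142%, J 90.8% and Q 0%.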